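**Retrosynthetic overview**

1. Target 30 ⇐ diol 26 (aryl silyl ether cleavage; Yamaguchi tigloylation of the C10 hydroxyl) ⇐ epoxy alcohol 23 (selenolate opening at C9, then selenoxide syn-elimination places the alkene at C8=C9).
2. Key C–O disconnection: the C4–O and C10–O bonds of 23 both come from diene 20 and one molecule of O2 (radical hydroperoxidation at C4, then intramolecular oxygen transfer to C9=C10).
3. Ring order: the cyclopentane is bought (3-methylcyclopent-2-enone 8); the seven-membered ring is closed second, by ring-closing metathesis of 19 (forms C9=C10).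
4. 19 ⇐ ketone 16 (enol triflate, isopropyl cross-coupling) ⇐ 8 + 9 + 4 + 7 (enantioselective conjugate addition sets C1; anti-aldol sets C5 and C6; the aldolate is aroylated in the flask).
5. Aldehyde 4 ⇐ (E)-pent-3-en-2-one 1 (CBS reduction, Claisen rearrangement; sets C8); acid chloride 7 ⇐ 4-hydroxybenzoic acid 5.

Numbering and target reading: daucane locants are used throughout (five-membered ring C1–C2–C3–C4–C5, seven-membered ring C1–C5–C6–C7–C8–C9–C10; C15 = methyl on C1, C14 = methyl on C8, isopropyl on C4). β is the face of the C1 methyl, α the face of H5. The target is made exactly as drawn: 4α-OH (4β-isopropyl), 5α-H, 6α-aroyloxy, 10α-tigloyloxy, that is (1S,4S,5S,6S,10R).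

**Route**

Step 1
Reactants: 1 (E)-pent-3-en-2-one
Product: 2 (R,E)-pent-3-en-2-ol
Conditions: (S)-2-methyl-CBS-oxazaborolidine (10 mol %), catecholborane, PhMe, −78 °C; then H2O
Reagents that add atoms: none
Why: Corey–Bakshi–Shibata reduction, in which the oxazaborolidine–borane complex binds the ketone with the propenyl group as the large substituent and delivers hydride to one carbonyl face, setting the (R)-carbinol centre.

Step 2
Reactants: 2 (R,E)-pent-3-en-2-ol
Product: 4 (R,E)-3-methylhex-4-enal, via allyl vinyl ether 3 (not isolated)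
Conditions: ethyl vinyl ether (solvent), Hg(OAc)2 (5 mol %), reflux; concentrate; then PhMe, 130 °C (sealed tube)
Reagents that add atoms: ethyl vinyl ether, C=COCC
Why: Mercury-catalysed transetherification followed by Claisen rearrangement through a chair transition state with the carbinol methyl equatorial, which transfers the carbinol chirality suprafacially to C3 of the aldehyde (the future C8, R) and gives the E-alkene.

Step 3
Reactants: 5 4-hydroxybenzoic acid
Product: 6 triisopropylsilyl 4-(triisopropylsilyloxy)benzoate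
Conditions: iPr3SiCl (2.2 equiv), imidazole, DMF, 23 °C
Reagents that add atoms: chlorotriisopropylsilane, CC(C)[Si](Cl)(C(C)C)C(C)C
Why: Imidazole-promoted silylation of both the phenol and the carboxylic acid; no stereocentre is involved.

Step 4
Reactants: 6 triisopropylsilyl 4-(triisopropylsilyloxy)benzoate
Product: 7 4-(triisopropylsilyloxy)benzoyl chloride
Conditions: (COCl)2, DMF (cat.), CH2Cl2, 0 → 23 °C
Reagents that add atoms: oxalyl chloride, O=C(Cl)C(=O)Cl
Why: Vilsmeier-type conversion of a silyl ester directly into the acid chloride under neutral conditions, which leaves the aryl silyl ether intact.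

Step 5
Reactants: 8 3-methylcyclopent-2-en-1-one; 9 ethynyltrimethylsilane
Product: 12 (S)-trimethyl{[3-methyl-3-(1-(trimethylsilyl)vinyl)cyclopent-1-en-1-yl]oxy}silane, via alkenylalane 10 (not isolated), via aluminium enolate 11 (not isolated)
Conditions: 9, iBu2AlH, hexanes, 55 °C; then 8, Cu(OTf)2 (5 mol %), chiral sulfonate-bearing NHC ligand (6 mol %, from its imidazolinium salt; the enantiomer that gives the S product), THF, −30 °C; then Me3SiOTf, −78 → 0 °C
Reagents that add atoms: trimethylsilyl trifluoromethanesulfonate, C[Si](C)(C)OS(=O)(=O)C(F)(F)F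
Why: Hydroalumination places aluminium on the silicon-bearing alkyne carbon, copper–NHC-catalysed enantioselective conjugate addition of the resulting alkenylalane creates the C1 quaternary centre under catalyst control, and silylation traps the regiodefined enolate (C4=C5).

Step 6
Reactants: 12 silyl enol ether from step 5; 4 (R,E)-3-methylhex-4-enal; 7 4-(triisopropylsilyloxy)benzoyl chloride
Product: 15 (1S,3R,E)-3-methyl-1-{(1S,2S)-2-methyl-5-oxo-2-[1-(trimethylsilyl)vinyl]cyclopentyl}hex-4-en-1-yl 4-(triisopropylsilyloxy)benzoate, via lithium enolate 13 (not isolated), via chlorozinc aldolate 14 (not isolated)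
Conditions: MeLi, THF, 0 °C; ZnCl2, −78 °C; 4, −78 → −40 °C; then 7, DMAP (cat.), −40 → 0 °C
Reagents that add atoms: none
Why: Directed aldol addition through a closed Zimmerman–Traxler transition state, in which the aldehyde approaches the enolate face anti to the bulky silylvinyl group (new C5–C6 bond cis to the C1 methyl, H5 α) and the ring-locked E-enolate gives the anti aldolate (C6, S), which is O-acylated in the flask before it can revert.

Step 7
Reactants: 15 aroyloxy ketone from step 6
Product: 16 (1S,3R,E)-3-methyl-1-[(1S,2R)-2-methyl-5-oxo-2-vinylcyclopentyl]hex-4-en-1-yl 4-(triisopropylsilyloxy)benzoate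
Conditions: CF3CO2H, CH2Cl2, 0 → 23 °C
Reagents that add atoms: none
Why: Protodesilylation of the vinylsilane by ipso protonation (β-silicon stabilisation of the cation), which leaves the ketone, the ester, the aryl silyl ether and the disubstituted alkene untouched and no stereocentre affected.

Step 8
Reactants: 16 vinyl ketone from step 7
Product: 18 (1S,3R,E)-3-methyl-1-[(1S,5R)-5-methyl-2-(trifluoromethylsulfonyloxy)-5-vinylcyclopent-2-en-1-yl]hex-4-en-1-yl 4-(triisopropylsilyloxy)benzoate, via potassium enolate 17 (not isolated)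
Conditions: KN(SiMe3)2, THF, −78 °C; then PhNTf2, −78 → 0 °C
Reagents that add atoms: N-phenylbis(trifluoromethanesulfonimide), O=S(=O)(N(c1ccccc1)S(=O)(=O)C(F)(F)F)C(F)(F)F
Why: Kinetic deprotonation occurs at the unhindered C3 methylene and not at the tertiary, flanked C5–H (which also avoids β-elimination of the C6 ester), and O-triflation of the enolate gives the C3=C4 enol triflate.

Step 9
Reactants: 18 enol triflate from step 8
Product: 19 (1S,3R,E)-1-[(1R,5R)-2-isopropyl-5-methyl-5-vinylcyclopent-2-en-1-yl]-3-methylhex-4-en-1-yl 4-(triisopropylsilyloxy)benzoate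
Conditions: iPrMgBr, Fe(acac)3 (5 mol %), THF/NMP, −30 °C
Reagents that add atoms: isopropylmagnesium bromide, CC(C)[Mg]Br
Why: Iron-catalysed Kumada-type cross-coupling of an alkenyl triflate with a secondary alkyl Grignard reagent, which is fast enough at −30 °C for the aryl ester to survive and installs the isopropyl group on C4 without touching a stereocentre.

Step 10
Reactants: 19 triene from step 9
Product: 20 8βH-dauca-3,9-dien-6α-yl 4-(triisopropylsilyloxy)benzoate (trans-fused: C15 β; H5 α; C14 α)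
Conditions: second-generation Hoveyda–Grubbs catalyst (5 mol %), PhMe (0.002 M), 80 °C
Reagents that add atoms: none
Why: Ring-closing metathesis between the C1 vinyl group and the propenyl terminus closes the seven-membered ring as the cis C9=C10 alkene with loss of propene, while the trisubstituted cyclopentene does not react and all stereocentres are carried through.

Step 11
Reactants: 20 bicyclic diene from step 10
Product: 23 9α,10α-epoxy-4α-hydroxy-8βH-daucan-6α-yl 4-(triisopropylsilyloxy)benzoate, via triethylsilyl peroxide 21 (not isolated), via hydroperoxide 22 (not isolated)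
Conditions: Co(thd)2 (5 mol %; thd = 2,2,6,6-tetramethylheptane-3,5-dionate), Et3SiH, O2 (1 atm), ClCH2CH2Cl, 23 °C; then MeOH, pyridinium p-toluenesulfonate (cat.), 0 °C; then VO(acac)2 (5 mol %), CH2Cl2, 0 → 23 °C
Reagents that add atoms: dioxygen, O=O
Why: Proposed new method: an aerobic hydroxy-epoxidation by oxygen relay, in which cobalt-hydride hydrogen-atom transfer to the trisubstituted C3=C4 alkene gives the tertiary C4 radical that captures O2 on the face anti to the pseudo-axial C1 methyl (α) and is silylated (closest known reaction for this half: Mukaiyama–Isayama hydroperoxysilylation, to which the cis-1,2-disubstituted C9=C10 alkene is inert), after which the freed C4 hydroperoxide, held 1,3-cis to C10 on the cyclopentane, binds vanadium (oxidised in the flask to the pentavalent state) as an alkylperoxo ligand and passes its distal oxygen to the α face of C9=C10 (closest known reactions: vanadium/tert-butyl hydroperoxide epoxidation of homoallylic alcohols and titanium-mediated oxygen transfer from allylic hydroperoxides), so that one O2 forms the C4–O and C10–O bonds and sets both stereocentres while only the α-hydroperoxide can reach the alkene.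

Step 12
Reactants: 23 epoxy alcohol from step 11
Product: 26 4α,10α-dihydroxydauc-8-en-6α-yl 4-(triisopropylsilyloxy)benzoate, via hydroxy selenide 24 (not isolated), via selenoxide 25 (not isolated)
Conditions: (PhSe)2, NaBH4, EtOH, 0 → 40 °C; then H2O2 (30 % aq.), pyridine, THF, 0 → 23 °C
Reagents that add atoms: none
Why: Sharpless-type epoxide-to-allylic-alcohol transposition, in which selenolate opens the epoxide by SN2 attack at C9 (C10 is neopentyl) from the β face and the derived selenoxide undergoes syn-elimination with the cis C8–H (β, fixed in step 2) and away from the carbinol, giving the C8=C9 alkene while the C10–O bond and its α configuration stay untouched.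

Step 13
Reactants: 26 diol from step 12; 27 tiglic acid
Product: 29 4α-hydroxy-6α-[4-(triisopropylsilyloxy)benzoyloxy]dauc-8-en-10α-yl (E)-2-methylbut-2-enoate, via mixed anhydride 28 (not isolated)
Conditions: 27, 2,4,6-trichlorobenzoyl chloride, Et3N, THF, 23 °C; then 26, DMAP, PhMe, 60 °C
Reagents that add atoms: none
Why: Yamaguchi esterification acylates the secondary allylic C10 hydroxyl while the tertiary C4 hydroxyl is too hindered to react, and because only the acyl–oxygen bond is formed the C10 configuration and the E geometry of the tiglate are retained.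

Step 14
Reactants: 29 silyl-protected diester from step 13
Product: 30 target, 4α-hydroxy-6α-(4-hydroxybenzoyloxy)dauc-8-en-10α-yl (E)-2-methylbut-2-enoate
Conditions: Bu4NF, AcOH, THF, 0 °C
Reagents that add atoms: none
Why: Fluoride-mediated cleavage of the aryl silyl ether, buffered with acetic acid so that the two esters and the allylic system are not attacked; no stereocentre is affected.

**Compound list**

1 | (E)-pent-3-en-2-one | C/C=C/C(C)=O | starting material
2 | (R,E)-pent-3-en-2-ol | C[C@@H](O)/C=C/C | intermediate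
3 | (R,E)-4-(vinyloxy)pent-2-ene | C[C@@H](OC=C)/C=C/C | intermediate
4 | (R,E)-3-methylhex-4-enal | O=CC[C@@H](C)/C=C/C | intermediate
5 | 4-hydroxybenzoic acid | O=C(O)c1ccc(O)cc1 | starting material
6 | triisopropylsilyl 4-(triisopropylsilyloxy)benzoate | CC(C)[Si](C(C)C)(C(C)C)OC(=O)c1ccc(O[Si](C(C)C)(C(C)C)C(C)C)cc1 | intermediate
7 | 4-(triisopropylsilyloxy)benzoyl chloride | O=C(Cl)c1ccc(O[Si](C(C)C)(C(C)C)C(C)C)cc1 | intermediate
8 | 3-methylcyclopent-2-en-1-one | CC1=CC(=O)CC1 | starting material
9 | ethynyltrimethylsilane | C#C[Si](C)(C)C | starting material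
10 | diisobutyl[1-(trimethylsilyl)vinyl]alane | C=C([Si](C)(C)C)[Al](CC(C)C)CC(C)C | intermediate
11 | diisobutylaluminium enolate of (S)-3-methyl-3-[1-(trimethylsilyl)vinyl]cyclopentanone (enolate C4=C5) | CC(C)C[Al](CC(C)C)OC1=C[C@@](C)(C(=C)[Si](C)(C)C)CC1 | intermediate
12 | (S)-trimethyl{[3-methyl-3-(1-(trimethylsilyl)vinyl)cyclopent-1-en-1-yl]oxy}silane | C[Si](C)(C)OC1=C[C@@](C)(C(=C)[Si](C)(C)C)CC1 | intermediate
13 | lithium enolate corresponding to 12 | [Li]OC1=C[C@@](C)(C(=C)[Si](C)(C)C)CC1 | intermediate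
14 | chlorozinc alkoxide of (2S,3S)-2-[(1S,3R,E)-1-hydroxy-3-methylhex-4-en-1-yl]-3-methyl-3-[1-(trimethylsilyl)vinyl]cyclopentan-1-one | O=C1CC[C@](C)(C(=C)[Si](C)(C)C)[C@H]1[C@@H](O[Zn]Cl)C[C@@H](C)/C=C/C | intermediate
15 | (1S,3R,E)-3-methyl-1-{(1S,2S)-2-methyl-5-oxo-2-[1-(trimethylsilyl)vinyl]cyclopentyl}hex-4-en-1-yl 4-(triisopropylsilyloxy)benzoate | O=C1CC[C@](C)(C(=C)[Si](C)(C)C)[C@H]1[C@@H](OC(=O)c2ccc(O[Si](C(C)C)(C(C)C)C(C)C)cc2)C[C@@H](C)/C=C/C | intermediate
16 | (1S,3R,E)-3-methyl-1-[(1S,2R)-2-methyl-5-oxo-2-vinylcyclopentyl]hex-4-en-1-yl 4-(triisopropylsilyloxy)benzoate | O=C1CC[C@](C)(C=C)[C@H]1[C@@H](OC(=O)c2ccc(O[Si](C(C)C)(C(C)C)C(C)C)cc2)C[C@@H](C)/C=C/C | intermediate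
17 | potassium enolate of 16 (enolate C3=C4) | [K]OC1=CC[C@](C)(C=C)[C@H]1[C@@H](OC(=O)c2ccc(O[Si](C(C)C)(C(C)C)C(C)C)cc2)C[C@@H](C)/C=C/C | intermediate
18 | (1S,3R,E)-3-methyl-1-[(1S,5R)-5-methyl-2-(trifluoromethylsulfonyloxy)-5-vinylcyclopent-2-en-1-yl]hex-4-en-1-yl 4-(triisopropylsilyloxy)benzoate | O=S(=O)(OC1=CC[C@](C)(C=C)[C@H]1[C@@H](OC(=O)c2ccc(O[Si](C(C)C)(C(C)C)C(C)C)cc2)C[C@@H](C)/C=C/C)C(F)(F)F | intermediate
19 | (1S,3R,E)-1-[(1R,5R)-2-isopropyl-5-methyl-5-vinylcyclopent-2-en-1-yl]-3-methylhex-4-en-1-yl 4-(triisopropylsilyloxy)benzoate | CC(C)C1=CC[C@](C)(C=C)[C@H]1[C@@H](OC(=O)c2ccc(O[Si](C(C)C)(C(C)C)C(C)C)cc2)C[C@@H](C)/C=C/C | intermediate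
20 | 8βH-dauca-3,9-dien-6α-yl 4-(triisopropylsilyloxy)benzoate (trans-fused; C15 β, H5 α, C14 α) | C1=C[C@H](C)C[C@H](OC(=O)c3ccc(O[Si](C(C)C)(C(C)C)C(C)C)cc3)[C@@H]2[C@]1(C)CC=C2C(C)C | intermediate
21 | 4α-(triethylsilylperoxy)-8βH-dauc-9-en-6α-yl 4-(triisopropylsilyloxy)benzoate | C1=C[C@H](C)C[C@H](OC(=O)c3ccc(O[Si](C(C)C)(C(C)C)C(C)C)cc3)[C@@H]2[C@]1(C)CC[C@]2(OO[Si](CC)(CC)CC)C(C)C | intermediate
22 | 4α-hydroperoxy-8βH-dauc-9-en-6α-yl 4-(triisopropylsilyloxy)benzoate | C1=C[C@H](C)C[C@H](OC(=O)c3ccc(O[Si](C(C)C)(C(C)C)C(C)C)cc3)[C@@H]2[C@]1(C)CC[C@]2(OO)C(C)C | intermediate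
23 | 9α,10α-epoxy-4α-hydroxy-8βH-daucan-6α-yl 4-(triisopropylsilyloxy)benzoate | O1[C@@H]2[C@H]1[C@H](C)C[C@H](OC(=O)c4ccc(O[Si](C(C)C)(C(C)C)C(C)C)cc4)[C@@H]3[C@]2(C)CC[C@]3(O)C(C)C | intermediate
24 | 4α,10α-dihydroxy-9β-(phenylselanyl)-8βH-daucan-6α-yl 4-(triisopropylsilyloxy)benzoate | O[C@@H]1[C@@H]([Se]c2ccccc2)[C@H](C)C[C@H](OC(=O)c4ccc(O[Si](C(C)C)(C(C)C)C(C)C)cc4)[C@@H]3[C@]1(C)CC[C@]3(O)C(C)C | intermediate
25 | 4α,10α-dihydroxy-9β-(phenylseleninyl)-8βH-daucan-6α-yl 4-(triisopropylsilyloxy)benzoate (mixture at selenium) | O[C@@H]1[C@@H]([Se](=O)c2ccccc2)[C@H](C)C[C@H](OC(=O)c4ccc(O[Si](C(C)C)(C(C)C)C(C)C)cc4)[C@@H]3[C@]1(C)CC[C@]3(O)C(C)C | intermediate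
26 | 4α,10α-dihydroxydauc-8-en-6α-yl 4-(triisopropylsilyloxy)benzoate | O[C@@H]1C=C(C)C[C@H](OC(=O)c3ccc(O[Si](C(C)C)(C(C)C)C(C)C)cc3)[C@@H]2[C@]1(C)CC[C@]2(O)C(C)C | intermediate
27 | tiglic acid, (E)-2-methylbut-2-enoic acid | C/C=C(\C)C(=O)O | starting material
28 | (E)-2-methylbut-2-enoic 2,4,6-trichlorobenzoic anhydride | C/C=C(\C)C(=O)OC(=O)c1c(Cl)cc(Cl)cc1Cl | intermediate
29 | 4α-hydroxy-6α-[4-(triisopropylsilyloxy)benzoyloxy]dauc-8-en-10α-yl (E)-2-methylbut-2-enoate | C/C=C(\C)C(=O)O[C@@H]1C=C(C)C[C@H](OC(=O)c3ccc(O[Si](C(C)C)(C(C)C)C(C)C)cc3)[C@@H]2[C@]1(C)CC[C@]2(O)C(C)C | intermediate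
30 | (1S,4S,5S,6S,10R)-4-hydroxy-6-(4-hydroxybenzoyloxy)dauc-8-en-10-yl (E)-2-methylbut-2-enoate | C/C=C(\C)C(=O)O[C@@H]1C=C(C)C[C@H](OC(=O)c2ccc(O)cc2)[C@@H]2[C@]1(C)CC[C@]2(O)C(C)C | target

**Step count and risks**

Total step count: 14. Longest linear sequence: 11 steps (1 → 2 → 4 → 15 → 16 → 18 → 19 → 20 → 23 → 26 → 29 → 30; the sequence from 5 is equally long).

The three steps most likely to fail:

Step 6 (aldol and acylation in one flask). The enolate carbon is neopentyl, and both the facial selectivity at C5 and the anti selectivity at C6 rest on a closed transition state that may be only moderately selective. The fallback sets out from 12 (with 4) and comes back at 15. It replaces the metal-enolate aldol by a TiCl4-mediated Mukaiyama aldol (CH2Cl2, −78 °C, open transition state), which gives the free aldol (2S,3S)-2-[(1S,3R,E)-1-hydroxy-3-methylhex-4-en-1-yl]-3-methyl-3-[1-(trimethylsilyl)vinyl]cyclopentan-1-one F1. This is isolated, freed of its C6 epimer by chromatography, and acylated in a separate operation with 7 (pyridine, DMAP, CH2Cl2) to give 15.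

Step 10 (ring-closing metathesis). The vinyl group sits on a quaternary carbon and the ring formed is trans-fused to a cyclopentene that carries a bulky isopropyl group next to the reacting arm. The fallback sets out from 16 and comes back at 20, changing the order of events. The metathesis is run on the less congested ketone 16 (same catalyst) to give the bicyclic ketone 1β,8α-dimethyl-4-oxo-5αH-bicyclo[5.3.0]dec-9-en-6α-yl 4-(triisopropylsilyloxy)benzoate F2 (daucane locants). This is converted with KN(SiMe3)2 and PhNTf2 into the corresponding C3=C4 enol triflate F3, and iron-catalysed coupling with iPrMgBr then gives 20.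

Step 11 (the proposed oxygen relay). The hydroperoxysilylation may not be fully α-selective at C4, the hydroperoxide may be reduced or decomposed by residual cobalt before it meets vanadium, and the intramolecular oxygen transfer is without precedent. The fallback uses known chemistry, sets out from 20 and comes back at 23. Mukaiyama hydration (Mn(dpm)3, dpm = dipivaloylmethanate, PhSiH3, O2, iPrOH, 0 °C; then PPh3) gives the tertiary alcohol 4α-hydroxy-8βH-dauc-9-en-6α-yl 4-(triisopropylsilyloxy)benzoate F4. Hydroxyl-directed epoxidation of its C9=C10 alkene (VO(acac)2, tBuOOH, CH2Cl2, or m-CPBA with NaHCO3) from the α face then gives 23.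

**Further compounds**

F1 | step 6 | (2S,3S)-2-[(1S,3R,E)-1-hydroxy-3-methylhex-4-en-1-yl]-3-methyl-3-[1-(trimethylsilyl)vinyl]cyclopentan-1-one | O=C1CC[C@](C)(C(=C)[Si](C)(C)C)[C@H]1[C@@H](O)C[C@@H](C)/C=C/C
F2 | step 10 | 1β,8α-dimethyl-4-oxo-5αH-bicyclo[5.3.0]dec-9-en-6α-yl 4-(triisopropylsilyloxy)benzoate (daucane locants) | C1=C[C@H](C)C[C@H](OC(=O)c3ccc(O[Si](C(C)C)(C(C)C)C(C)C)cc3)[C@@H]2[C@]1(C)CCC2=O
F3 | step 10 | 1β,8α-dimethyl-4-(trifluoromethylsulfonyloxy)-5αH-bicyclo[5.3.0]deca-3,9-dien-6α-yl 4-(triisopropylsilyloxy)benzoate (daucane locants) | C1=C[C@H](C)C[C@H](OC(=O)c3ccc(O[Si](C(C)C)(C(C)C)C(C)C)cc3)[C@@H]2[C@]1(C)CC=C2OS(=O)(=O)C(F)(F)F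
F4 | step 11 | 4α-hydroxy-8βH-dauc-9-en-6α-yl 4-(triisopropylsilyloxy)benzoate | C1=C[C@H](C)C[C@H](OC(=O)c3ccc(O[Si](C(C)C)(C(C)C)C(C)C)cc3)[C@@H]2[C@]1(C)CC[C@]2(O)C(C)C
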